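**Plan**

- Target: 2-methoxy-6-nonadecyl-1,4-benzoquinone (quinone numbering: C1=O lies between C2–OMe and C6–C19H39; C3–H, C4=O, C5–H).
- Enabling feature: both substituents flank the same carbonyl (C1) and C3/C5 are bare CH, so the six ring carbons map onto a 4-(1-alkylvinyl)-4-hydroxy-3-methoxycyclobut-2-enone. Carbinol C4 becomes C1, ring C3(OMe) becomes C2, ring C2(H) becomes C3, the ring C=O becomes C4, the vinyl CH2 becomes C5 and the vinyl α-carbon becomes C6.
- Retrosynthetic cuts: (a) quinone to hydroquinone; (b) ring bond C4–C5 cut and C1···C4 rejoined (retro-6π, retro-4π), contracting the six-membered ring to a four-membered ring; (c) carbinol–vinyl bond C1–C6, giving methyl semisquarate and henicos-1-en-2-yllithium; (d) the allylic C–C bond of the chain, giving an octadecyl Grignard reagent and 2,3-dibromopropene.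
- Forward order: the chain is joined to a C3 vinyl bromide unit; the four-membered ring comes from dimethyl squarate (one methoxy exchanged for H); the two halves are joined at the carbinol carbon; the six-membered ring then arises in one thermal 4-to-6 ring expansion and is oxidised to the quinone.
- Stereochemistry: the target has no stereogenic element; the single stereocentre on the route (the carbinol carbon of the cyclobutenone) forms racemic and becomes an aromatic carbon in the key step.

Key step: step 4

**Step 1**
Reactants: 1 1-bromooctadecane; 2 2,3-dibromoprop-1-ene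
Product: 4 2-bromohenicos-1-ene, via octadecylmagnesium bromide 3 (not isolated)
Conditions: Mg turnings, THF, 45 °C; then added to 2 (1.3 equiv), CuI (5 mol %), THF, −10 °C to rt
Reagents that add atoms: none
Why: The primary alkyl Grignard reagent displaces the allylic bromide of 2 (copper-catalysed allylic substitution, where direct and SN2' attack give the same product) while the vinylic C–Br bond stays intact, a standard entry to 2-bromoalk-1-enes; alkane by-products of Wurtz coupling are inert in step 3 and are removed there.

**Step 2**
Reactants: 5 dimethyl squarate (3,4-dimethoxycyclobut-3-ene-1,2-dione)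
Product: 7 3-methoxycyclobut-3-ene-1,2-dione (methyl semisquarate), via hydroxycyclobutenone 6 (not isolated)
Conditions: LiAlH(OtBu)3 (1.05 equiv), THF, −78 °C, 1 M HCl quench; crude 6 in CH2Cl2, 12 M HCl (catalytic), rt
Reagents that add atoms: water, O (supplies the new ring carbonyl oxygen; the carbinol OH of 6 leaves as water)
Why: The bulky hydride should add once (1,2) to a squarate carbonyl to give carbinol 6, and acid then ionises the allylic hydroxyl to a methoxy-stabilised cyclobutenyl cation whose hydrolysis with loss of methanol gives the semisquarate, the established reduction–hydrolysis sequence for dialkyl squarates.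

**Step 3**
Reactants: 4 2-bromohenicos-1-ene; 7 3-methoxycyclobut-3-ene-1,2-dione
Product: 9 4-(henicos-1-en-2-yl)-4-hydroxy-3-methoxycyclobut-2-en-1-one (racemic), via henicos-1-en-2-yllithium 8 (not isolated)
Conditions: 4 (1.1 equiv), tBuLi (2.2 equiv), THF, −78 °C; cannulated into 7 (1.0 equiv), THF, −78 °C; sat. aq. NH4Cl at −78 °C; chromatography on Et3N-deactivated silica
Reagents that add atoms: none
Why: Bromine–lithium exchange gives the 1-alkylvinyllithium 8, which should add 1,2 to the ketone-like carbonyl C2 of 7 (attached to the methoxy-bearing carbon and not deactivated by vinylogous-ester resonance, unlike C1), the established regiochemistry of organolithium additions to 3-alkoxycyclobutenediones; the carbinol stereocentre forms racemic and is erased in step 4.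

**Step 4**
Reactants: 9 4-(henicos-1-en-2-yl)-4-hydroxy-3-methoxycyclobut-2-en-1-one
Product: 12 2-methoxy-6-nonadecylbenzene-1,4-diol, via dienylketene 10 (not isolated), via cyclohexadienone 11 (not isolated)
Conditions: degassed toluene (0.02 M), 110 °C, argon
Reagents that add atoms: none
Why: Heating should open the cyclobutenone by thermal conrotatory 4π-electrocyclic cleavage of the C1–C4 bond to the (Z)-dienylketene 10, whose ketene carbon and vinyl CH2 terminus then join by thermal disrotatory 6π-electrocyclisation to cyclohexa-2,4-dienone 11, and enolisation gives the aromatic hydroquinone 12. The closest known reaction type is the thermal ring expansion of squarate-derived 4-alkenyl- and 4-aryl-4-hydroxycyclobutenones to hydroquinones (Moore–Liebeskind ring expansion). The six-membered ring closes by 6π-electrocyclisation, four of its atoms coming from the four-membered ring and two from the vinyl group. No stereocentre is created, and the only one in 9 becomes an sp2 carbon. The step needs torquoselectivity in the ring opening, and the electron-donating C4 hydroxyl secures it by rotating outward, which places the vinyl group cis to the ketene; inward rotation of the hydroxyl would instead lead to a butenolide. Regiochemistry needs no control, because the connectivity of 9 already places the carbinol carbon between the methoxy-bearing and the alkyl-bearing carbons.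

**Step 5**
Reactants: 12 2-methoxy-6-nonadecylbenzene-1,4-diol
Product: 13 2-methoxy-6-nonadecylcyclohexa-2,5-diene-1,4-dione (target)
Conditions: Ag2O (2 equiv), Na2SO4, Et2O, rt
Reagents that add atoms: none
Why: Ag2O is a mild, neutral two-electron oxidant that should convert the p-hydroquinone to the p-benzoquinone without touching the methyl enol ether or the alkyl chain (hydroquinone-to-quinone oxidation).

**Compound list**

1 | 1-bromooctadecane | CCCCCCCCCCCCCCCCCCBr | starting material
2 | 2,3-dibromoprop-1-ene | C=C(Br)CBr | starting material
3 | octadecylmagnesium bromide | CCCCCCCCCCCCCCCCCC[Mg]Br | intermediate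
4 | 2-bromohenicos-1-ene | C=C(Br)CCCCCCCCCCCCCCCCCCC | intermediate
5 | dimethyl squarate (3,4-dimethoxycyclobut-3-ene-1,2-dione) | COC1=C(OC)C(=O)C1=O | starting material
6 | 4-hydroxy-2,3-dimethoxycyclobut-2-en-1-one (racemic) | COC1=C(OC)C(=O)C1O | intermediate
7 | 3-methoxycyclobut-3-ene-1,2-dione (methyl semisquarate) | COC1=CC(=O)C1=O | intermediate
8 | henicos-1-en-2-yllithium | [Li]C(=C)CCCCCCCCCCCCCCCCCCC | intermediate
9 | 4-(henicos-1-en-2-yl)-4-hydroxy-3-methoxycyclobut-2-en-1-one (racemic) | COC1=CC(=O)C1(O)C(=C)CCCCCCCCCCCCCCCCCCC | intermediate
10 | (3Z)-4-hydroxy-3-methoxy-5-methylidenetetracosa-1,3-dien-1-one (dienylketene) | O=C=C/C(OC)=C(/O)C(=C)CCCCCCCCCCCCCCCCCCC | intermediate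
11 | 4-hydroxy-3-methoxy-5-nonadecylcyclohexa-2,4-dien-1-one | COC1=CC(=O)CC(CCCCCCCCCCCCCCCCCCC)=C1O | intermediate
12 | 2-methoxy-6-nonadecylbenzene-1,4-diol | COc1cc(O)cc(CCCCCCCCCCCCCCCCCCC)c1O | intermediate
13 | 2-methoxy-6-nonadecylcyclohexa-2,5-diene-1,4-dione (2-methoxy-6-nonadecyl-1,4-benzoquinone) | CCCCCCCCCCCCCCCCCCCC1=CC(=O)C=C(OC)C1=O | target

**Count**

Total steps: 5. Longest linear sequence: 4 steps (steps 1, 3, 4, 5 or steps 2, 3, 4, 5).

**Steps most likely to fail**

1. Step 3. The waxy C21 bromide may come out of solution at −78 °C, so that bromine–lithium exchange stays incomplete and residual tBuLi adds to 7; over-addition to the dione is the second danger. The fallback makes the vinyllithium without halogen–metal exchange, by a Shapiro reaction. It sets out from 3 and comes back at 8. Grignard reagent 3 would be opened onto methyloxirane (CuI catalytic, THF, −30 °C, aq. NH4Cl work-up) to give henicosan-2-ol F1. Oxidation (Dess–Martin periodinane, CH2Cl2, rt) would give henicosan-2-one F2. Condensation with 2,4,6-tri(propan-2-yl)benzenesulfonohydrazide (MeOH, catalytic HCl, rt) would give the trisylhydrazone F3. Treating F3 with nBuLi (2.1 equiv, THF/TMEDA, −78 °C then 0 °C) should deprotonate the methyl group selectively, expel the sulfinate and N2, and leave a homogeneous solution of 8 free of tBuLi, which would be added to 7 as in step 3.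

2. Step 4. The free hydroxyl may rotate inward or trap the ketene to give a butenolide, or the monosubstituted ketene may oligomerise before it cyclises. The fallback removes the free hydroxyl before the ring expansion. It sets out from 9 and comes back at 12. Compound 9 would be silylated (Me3SiCl, imidazole, CH2Cl2, 0 °C) to 4-(henicos-1-en-2-yl)-3-methoxy-4-[(trimethylsilyl)oxy]cyclobut-2-en-1-one F4. The silyloxy group is a stronger outward-rotating donor and cannot lactonise. Thermolysis of F4 (toluene, 110 °C) should give 3-methoxy-5-nonadecyl-4-[(trimethylsilyl)oxy]phenol F5, and mild methanolysis (citric acid, MeOH, rt) would release 12.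

3. Step 2. A second hydride may add, or the methyl enol ether may hydrolyse during the acid stage, so that material is lost to the aqueous phase as semisquaric acid. The fallback accepts the hydrolysis and rebuilds the enol ether by O-methylation. It sets out from 6 and comes back at 7. Crude 6 would be hydrolysed completely (2 M aq. HCl, rt to 50 °C) to semisquaric acid F6 (3-hydroxycyclobut-3-ene-1,2-dione), isolated by evaporation and crystallisation. F6 would then be methylated with trimethyl orthoformate in methanol at reflux, the conditions that turn squaric acid into dimethyl squarate, to give 7.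

**Further compounds**

F1 | step 3 | henicosan-2-ol (racemic) | CC(O)CCCCCCCCCCCCCCCCCCC
F2 | step 3 | henicosan-2-one | CC(=O)CCCCCCCCCCCCCCCCCCC
F3 | step 3 | N'-[(2E)-henicosan-2-ylidene]-2,4,6-tri(propan-2-yl)benzenesulfonohydrazide | C/C(CCCCCCCCCCCCCCCCCCC)=N\NS(=O)(=O)c1c(C(C)C)cc(C(C)C)cc1C(C)C
F4 | step 4 | 4-(henicos-1-en-2-yl)-3-methoxy-4-[(trimethylsilyl)oxy]cyclobut-2-en-1-one (racemic) | COC1=CC(=O)C1(O[Si](C)(C)C)C(=C)CCCCCCCCCCCCCCCCCCC
F5 | step 4 | 3-methoxy-5-nonadecyl-4-[(trimethylsilyl)oxy]phenol | COc1cc(O)cc(CCCCCCCCCCCCCCCCCCC)c1O[Si](C)(C)C
F6 | step 2 | semisquaric acid (3-hydroxycyclobut-3-ene-1,2-dione) | OC1=CC(=O)C1=O
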